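## The problem

Guanipiperazine A (17) is a cis-2,5-dibenzylpiperazine whose two aryl groups are joined by a diaryl ether. Four atoms of the piperazine (C2, C3, N4 and C5), the two benzylic carbons, four carbons of the para-bridged ring B, the ether oxygen and three carbons of the meta-bridged ring A form a strained 14-membered meta,para-cyclophane. Ring A also carries a free phenol, and the second carbon ortho to that phenol is bonded to C8 of a guanine.

The only stereocentres are C2 and C5 of the piperazine, both S. They are 1,4-related across the ring, so neither can be relied on to set the other. Both are best taken from the chiral pool as α-carbons of an L-tyrosine, where they stay epimerisable only while a carbonyl group is next to them. The hard bond is the macrocyclic aryl–oxygen bond: a flat diketopiperazine holds the two arms too rigidly, so closure is realistic only on a saturated, conformationally mobile piperazine with cis benzyl arms.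

The groups that need care are the electron-rich phenol and diaryl ether (oxidants, electrophiles), the two secondary amines (they must be masked during oxidation and aldehyde chemistry) and the polar, poorly soluble aminopurinone, which is best built last.

The feature that makes the key step possible is the substitution pattern of the rings. In ring A the ether oxygen sits on C3, next to the phenolic C4–OH and meta to the benzylic carbon. Ring B is a para-alkylphenyl ether, so its oxygen is the phenol oxygen of a second tyrosine. This is the pattern of an ortho C–O coupling between two tyrosine phenols, and without the guanine the skeleton is a reduced, C2-symmetric cyclo(Tyr-Tyr). After such a coupling ring A keeps exactly one free position ortho to its hydroxyl group, and that is the carbon that bears the guanine.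

## Retrosynthesis

**17 from 16.** The last cut removes the two N–CO2tBu bonds, leading back to the bis-carbamate 16. The amines must stay masked until the purine is finished, because a free piperazine nitrogen would add to the aldehyde used for the annulation. tert-Butyl carbamates are preferred to benzyl carbamates because they survive hydrogenolysis, zinc, mild base and hot DMF, and fall to trifluoroacetic acid, which an 8-arylguanine tolerates. Compound 16 is no simpler in skeleton but is neutral and organic-soluble. The forward step only has to be a clean acidolysis.

**16 from 12 and 13.** The imidazole ring of the guanine is opened at C8–N7 and C8–N9. This gives the ring A salicylaldehyde 12, whose formyl carbon becomes C8, and the commercial triaminopyrimidinone 13. The neighbouring cut, the C8–aryl bond, would call for a protected 8-haloguanine and a hindered ortho-metallated phenol on the macrocycle; the annulation needs neither and removes all five nitrogens of the heterocycle in one move. The forward reaction must condense at the 5-amino group, close with the 6-amino group and dehydrogenate with an oxidant mild enough to spare the phenol.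

**12 from 11.** The ring A C–CHO bond is cut, leading to N,N'-di-Boc-piperazinomycin 11. No regiochemical choice is needed: ring A has one free ortho position, its para position is the benzylic carbon, and ring B has no hydroxyl group. A phenoxide-directed ortho-formylation is therefore sufficient, and it is preferred to electrophilic formylations in strong acid, which would remove the carbamates.

**11 from 10.** Three aryl C–H bonds are traced back to C–Br bonds of the tribromide 10. The bromines are control elements for the ring closure and have no place in the target. The ring A bromine of 10 sits on the future guanine carbon, but it cannot be addressed selectively beside the two ring B bromines, so all three are removed and the position is re-functionalised in the step to 12. The forward step is a plain hydrogenolysis that the carbamates and the diaryl ether survive.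

**10 from 8 (key disconnection).** The bond between the ring B oxygen and C3 of ring A is cut oxidatively. This opens the 14-membered ring and leads, through the bromodienone 9, to the tetrabromo bisphenol 8.

- Cutting the same oxygen from ring B instead (an Ullmann or SNAr closure) would need two different amino acids, one with a differentiated catechol and one with a para-halogen.
- Cutting the piperazine after the ether is in place would close the strained ring through C–N bonds next to epimerisable centres.
- The oxidative cut leads to a precursor in which both halves are the same, so no choice between the rings arises and one amino acid serves twice.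

The forward reaction must form C–O and not C–C, at an ortho carbon, within the molecule. The four ortho bromines, the blocked para positions and the cis arms on a flexible carbamate-protected piperazine are there to secure this. An anode is preferred to stoichiometric Tl(NO3)3.

**8 from 7 and 6.** The two N–Boc bonds are removed to give the free piperazine 7. The two ring methylenes next to nitrogen are then recognised as reduced lactam carbonyls, which leads to the diketopiperazine 6. Borane is required because it leaves aryl bromides alone. The carbamates are installed after the reduction, since they would not survive it.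

**6 from 4, 2 and 3, all from 1.** The two amide bonds of 6 are cut in turn: first the ring-closing lactam (amine 5 onto its own methyl ester, from the Boc dipeptide 4), then the peptide bond between ester 2 and acid 3. Both are made from 3,5-dibromo-L-tyrosine 1, which supplies both stereocentres and all four bromines. The stepwise, urethane-protected assembly is chosen over thermal self-condensation of the amino ester because it keeps the L,L (cis) relationship safe.

## Roads not taken

**Alternative 1:** The piperazine ring is cut at both C–N bonds next to the ring methylenes. The precursor is the open diaryl ether bis-aldehyde A2, which carries two N-Cbz α-amino aldehyde arms. Hydrogenolysis of A2 over Pd/C at high dilution would free both amines; they condense head-to-tail with the two aldehydes and are reduced in the same flask to piperazinomycin A1, so piperazine and macrocycle close together.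

- Merits: the ether bond of A2 is made intermolecularly, where the oxidative coupling of dihalophenols has no ring strain to fight, and no diketopiperazine, borane reduction or separate macrocyclisation is needed. In convergence this road is better than the chosen one.
- Weak points: α-amino aldehydes are configurationally labile, so A2 is at risk before and after its Cbz groups fall. After the double condensation the six-membered ring sits at a bis-imine oxidation level, where imine–enamine tautomerism would erase both stereocentres and dehydrogenation on Pd/C to an aromatic pyrazine ring is easy. The first imine still has to close the strained 14-membered ring against oligomers, and the aldehydes of A2 must survive the hydrogenolysis. A1 also emerges unprotected and must be converted into 11 before formylation.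
- Comparison: the chosen plan accepts a longer linear sequence in exchange for stereocentres that are never at risk after step 5 and a ring closure with precedent in this ring class.

**Alternative 2:** Only the imidazole ring is cut. The ring A salicylaldehyde A3 on the protected macrocycle, identical with 12, is condensed with 13, and the resulting aminal is dehydrogenated under air with Na2S2O5 in hot DMF to the di-Boc 8-arylguanine A4, identical with 16.

- Merits: the heterocycle of A4 comes from a cheap pyrimidine, no cross-coupling is used, and the step is late and convergent.
- Weak points: this road says nothing about the 14-membered ring, which is the real difficulty of the target.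
- Comparison: it is an endgame, not a ring strategy. For the purine it is the same as the chosen plan, which uses this reaction as step 10. The chosen plan adds the answer to the question it leaves open, namely how A3 is reached.

**Alternative 3:** The diaryl ether is traced to the 15-membered macrocyclic aryl ester A6, in which the ring A oxygen is acylated by a ring B para-carboxylic acid. Zerovalent nickel (Ni(cod)2 with 3,4-bis(dicyclohexylphosphino)thiophene and K3PO4 in hot toluene) would extrude CO from A6 and contract the lactone to N,N'-dibenzyl-O-methylpiperazinomycin A5.

- Merits: macrolactonisation to the phenolic ester A6 is a more dependable ring closure than a direct diaryl ether macrocyclisation, and no electron-rich ring is exposed to an oxidant. In both respects this road is better.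
- Weak points: decarbonylative ether formation is best established for esters of azine carboxylic acids in unstrained settings, so a plain para-alkylbenzoate contracting into a strained cyclophane lies at the edge of what is known. The precursor A6 needs two different, separately protected arylalanines in place of one amino acid. The O-methyl and N-benzyl groups of A5 must then be exchanged (a Lewis acid demethylation and a hydrogenolysis) before the phenol-directed formylation can follow.
- Comparison: the chosen plan sets against the safer lactonisation its C2-symmetric precursor from a single amino acid, a shorter protecting-group sequence and a key reaction of a known type.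

Key step: step 7

## Route

Assumption: the pyrimidine is used as its commercial 1:1 sulfate (13) and is freed in the flask by NaOAc; the target is written as the neutral lactam tautomer.

Step 1
Reactants: 1 3,5-dibromo-L-tyrosine
Product: 2 methyl 3,5-dibromo-L-tyrosinate hydrochloride
Conditions: SOCl2, MeOH, 0 °C to reflux
Reagents that add atoms: methanol, CO; thionyl chloride, O=S(Cl)Cl (source of the chloride of the salt)
Why: Fischer esterification driven by HCl formed in the flask; the ammonium salt cannot racemise and the dibromophenol is inert.

Step 2
Reactants: 1 3,5-dibromo-L-tyrosine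
Product: 3 N-Boc-3,5-dibromo-L-tyrosine
Conditions: Boc2O, NaOH, dioxane/H2O, 0 °C to rt; aq. KHSO4 to pH 3
Reagents that add atoms: di-tert-butyl dicarbonate, CC(C)(C)OC(=O)OC(=O)OC(C)(C)C
Why: Standard carbamate formation on the amine; any carbonate formed on the hindered, weakly nucleophilic dibromophenoxide is hydrolysed by the aqueous base.

Step 3
Reactants: 2 methyl 3,5-dibromo-L-tyrosinate hydrochloride; 3 N-Boc-3,5-dibromo-L-tyrosine
Product: 4 methyl N-Boc-3,5-dibromo-L-tyrosyl-3,5-dibromo-L-tyrosinate
Conditions: EDC·HCl, HOBt, N-methylmorpholine, DMF, 0 °C to rt
Reagents that add atoms: none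
Why: Carbodiimide/HOBt amide coupling of a urethane-protected acid, which does not racemise through an oxazolone; the primary amine outcompetes the flanked dibromophenoxides, and any aryl ester that forms is itself an active ester that passes its acyl group on to the amine.

Step 4
Reactants: 4 methyl N-Boc-3,5-dibromo-L-tyrosyl-3,5-dibromo-L-tyrosinate
Product: 6 (3S,6S)-3,6-bis(3,5-dibromo-4-hydroxybenzyl)piperazine-2,5-dione, via dipeptide amine formate 5 (not isolated)
Conditions: HCO2H, rt; evaporate; sec-BuOH/toluene, reflux
Reagents that add atoms: none
Why: Acidolysis of the Boc group followed by thermal 6-exo-trig lactamisation of the dipeptide ester, the standard diketopiperazine closure; the L,L dipeptide gives the cis ring and both stereocentres are carried over unchanged.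

Step 5
Reactants: 6 (3S,6S)-3,6-bis(3,5-dibromo-4-hydroxybenzyl)piperazine-2,5-dione
Product: 7 (2S,5S)-2,5-bis(3,5-dibromo-4-hydroxybenzyl)piperazine
Conditions: BH3·THF (excess), THF, reflux; MeOH, then 6 M HCl, reflux; aq. NaHCO3 to pH 7–8
Reagents that add atoms: none
Why: Borane reduction of secondary lactams to amines; borane, unlike LiAlH4, leaves aryl bromides alone, the α-centres are not enolised under these conditions, and the acid treatment breaks the amine–borane and aryl borate complexes.

Step 6
Reactants: 7 (2S,5S)-2,5-bis(3,5-dibromo-4-hydroxybenzyl)piperazine
Product: 8 di-tert-butyl (2S,5S)-2,5-bis(3,5-dibromo-4-hydroxybenzyl)piperazine-1,4-dicarboxylate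
Conditions: Boc2O, Et3N, THF/H2O, rt; then K2CO3, MeOH, rt
Reagents that add atoms: di-tert-butyl dicarbonate, CC(C)(C)OC(=O)OC(=O)OC(C)(C)C
Why: Carbamoylation of the two secondary amines; the acidic but hindered phenols react poorly, and any aryl tert-butyl carbonate is removed by the mild methanolysis, which does not touch N-Boc groups.

Step 7
Reactants: 8 di-tert-butyl (2S,5S)-2,5-bis(3,5-dibromo-4-hydroxybenzyl)piperazine-1,4-dicarboxylate
Product: 10 N,N'-di-Boc-tribromopiperazinomycin, via macrocyclic bromodienone 9 (not isolated)
Conditions: constant current (about 2 F/mol), glassy-carbon anode, Pt cathode, undivided cell, LiClO4 (0.1 M), MeOH, 1 mM, rt; evaporate; then Zn dust, AcOH/THF, rt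
Reagents that add atoms: none
Why: The reaction is the anodic counterpart of the Tl(NO3)3 oxidation of ortho,ortho'-dihalophenols to diaryl ethers followed by zinc reduction, the established entry to isodityrosine-type macrocycles. Two-electron oxidation of one dibromophenol of 8 at the carbon anode, with loss of a proton, should give a phenoxonium ion whose positive charge lies on the two bromine-bearing ortho carbons and the blocked para carbon. The hydroxyl oxygen of the other ring adds to one ortho carbon and so closes the 14-membered ring; the attacked trigonal carbon and its neighbours C2 and C1 of ring A lie in the new ring, so the closure is formally endo, and it leaves the 6-aryloxy-6-bromocyclohexa-2,4-dienone 9. Zinc in acetic acid then transfers two electrons to 9, bromide leaves and ring A rearomatises to the phenol of 10. No stereocentre is created in 10: the sp3 carbon of 9 is transient and its configuration is irrelevant, and the (2S,5S) centres are remote from the redox events. The step needs C–O over C–C coupling and ortho over para attack; the four ortho bromines block carbon–carbon bond formation and provide the group lost on reduction, and the para positions carry the benzylic carbons. It also needs ring closure to beat oligomerisation, which high dilution and the cis arms on the mobile di-Boc piperazine should secure, and no choice between the rings arises because 8 is C2-symmetric. The carbamate nitrogens are oxidised only at clearly higher potential than a phenol, so a low current density and about two faradays per mole should leave them untouched.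

Step 8
Reactants: 10 N,N'-di-Boc-tribromopiperazinomycin
Product: 11 N,N'-di-Boc-piperazinomycin
Conditions: H2 (1 atm), 10% Pd/C, Et3N, MeOH/EtOAc, rt
Reagents that add atoms: none
Why: Catalytic hydrogenolysis of the three aryl C–Br bonds; Et3N traps the HBr so that the Boc groups survive, and the diaryl ether, phenol and carbamates are inert to Pd/H2.

Step 9
Reactants: 11 N,N'-di-Boc-piperazinomycin
Product: 12 N,N'-di-Boc-formylpiperazinomycin (formyl group on the ring A carbon ortho to the phenol)
Conditions: MgCl2, Et3N, (CH2O)n, MeCN, reflux; aq. citric acid
Reagents that add atoms: paraformaldehyde (formaldehyde), C=O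
Why: Casnati–Skattebøl ortho-formylation: the ArOMgCl phenoxide delivers formaldehyde to the ortho carbon through a chelate and a second formaldehyde takes up hydride to give the aldehyde; ring A has one free ortho position, its para position is the benzylic carbon and ring B has no phenol, so only one aldehyde can form.

Step 10
Reactants: 12 N,N'-di-Boc-formylpiperazinomycin; 13 2,5,6-triaminopyrimidin-4(3H)-one sulfate
Product: 16 N,N'-di-Boc-guanipiperazine A, via Schiff base 14 (not isolated), via dihydroguanine 15 (not isolated)
Conditions: NaOAc, Na2S2O5, DMF/H2O, 110 °C, open to air
Reagents that add atoms: none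
Why: Traube-type imidazole annulation as used for 8-arylpurines and 2-arylbenzimidazoles: the 5-amino group, the most nucleophilic of the three, condenses with the aldehyde (as its bisulfite adduct) to 14, the 6-amino group adds to the C=N bond to give the 7,8-dihydropurine 15, and air dehydrogenates it to the aromatic purine; the acetate buffer protects the Boc groups and the oxidant is too mild to attack the phenol.

Step 11
Reactants: 16 N,N'-di-Boc-guanipiperazine A
Product: 17 guanipiperazine A
Conditions: TFA/CH2Cl2 (1:2), 0 °C to rt; evaporate; aq. NH3 to pH 8
Reagents that add atoms: none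
Why: Acidolysis of the two tert-butyl carbamates; the 8-arylguanine, phenol and diaryl ether are stable to trifluoroacetic acid, the stereocentres carry no acidifying group, and neutralisation releases the free base.

## Compound list

1 | 3,5-dibromo-L-tyrosine | N[C@@H](Cc1cc(Br)c(O)c(Br)c1)C(=O)O | starting material
2 | methyl 3,5-dibromo-L-tyrosinate hydrochloride | N[C@@H](Cc1cc(Br)c(O)c(Br)c1)C(=O)OC.Cl | intermediate
3 | N-Boc-3,5-dibromo-L-tyrosine | CC(C)(C)OC(=O)N[C@@H](Cc1cc(Br)c(O)c(Br)c1)C(=O)O | intermediate
4 | methyl N-Boc-3,5-dibromo-L-tyrosyl-3,5-dibromo-L-tyrosinate | CC(C)(C)OC(=O)N[C@@H](Cc1cc(Br)c(O)c(Br)c1)C(=O)N[C@@H](Cc1cc(Br)c(O)c(Br)c1)C(=O)OC | intermediate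
5 | methyl 3,5-dibromo-L-tyrosyl-3,5-dibromo-L-tyrosinate formate (not isolated) | N[C@@H](Cc1cc(Br)c(O)c(Br)c1)C(=O)N[C@@H](Cc1cc(Br)c(O)c(Br)c1)C(=O)OC.OC=O | intermediate
6 | (3S,6S)-3,6-bis(3,5-dibromo-4-hydroxybenzyl)piperazine-2,5-dione | Oc1c(Br)cc(cc1Br)C[C@H]1C(=O)N[C@H](C(=O)N1)Cc1cc(Br)c(O)c(Br)c1 | intermediate
7 | (2S,5S)-2,5-bis(3,5-dibromo-4-hydroxybenzyl)piperazine | Oc1c(Br)cc(cc1Br)C[C@H]1CN[C@H](CN1)Cc1cc(Br)c(O)c(Br)c1 | intermediate
8 | di-tert-butyl (2S,5S)-2,5-bis(3,5-dibromo-4-hydroxybenzyl)piperazine-1,4-dicarboxylate | Oc1c(Br)cc(cc1Br)C[C@H]1CN(C(=O)OC(C)(C)C)[C@H](CN1C(=O)OC(C)(C)C)Cc1cc(Br)c(O)c(Br)c1 | intermediate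
9 | macrocyclic 6-aryloxy-2,6-dibromocyclohexa-2,4-dienone (ring A as dienone, ring B oxygen on its C6; C6 configuration undefined; not isolated) | O=C1C(Br)=CC2=CC1(Br)Oc1c(Br)cc(cc1Br)C[C@H]1CN(C(=O)OC(C)(C)C)[C@H](CN1C(=O)OC(C)(C)C)C2 | intermediate
10 | N,N'-di-Boc-tribromopiperazinomycin (ring A: 4-hydroxy, 5-bromo, ether oxygen on C3; ring B: 3,5-dibromo, ether oxygen on C4; (2S,5S)) | Oc1c(Br)cc2cc1Oc1c(Br)cc(cc1Br)C[C@H]1CN(C(=O)OC(C)(C)C)[C@H](CN1C(=O)OC(C)(C)C)C2 | intermediate
11 | N,N'-di-Boc-piperazinomycin | Oc1ccc2cc1Oc1ccc(cc1)C[C@H]1CN(C(=O)OC(C)(C)C)[C@H](CN1C(=O)OC(C)(C)C)C2 | intermediate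
12 | N,N'-di-Boc-formylpiperazinomycin (CHO on the ring A carbon ortho to OH) | O=Cc1cc2cc(c1O)Oc1ccc(cc1)C[C@H]1CN(C(=O)OC(C)(C)C)[C@H](CN1C(=O)OC(C)(C)C)C2 | intermediate
13 | 2,5,6-triaminopyrimidin-4(3H)-one sulfate | Nc1nc(N)c(N)c(=O)[nH]1.OS(=O)(=O)O | starting material
14 | Schiff base of 12 with the 5-amino group of the pyrimidinone, E (not isolated) | Nc1nc(N)c(/N=C/c2cc3cc(c2O)Oc2ccc(cc2)C[C@H]2CN(C(=O)OC(C)(C)C)[C@H](CN2C(=O)OC(C)(C)C)C3)c(=O)[nH]1 | intermediate
15 | 8-aryl-7,8-dihydroguanine (C8 configuration undefined; not isolated) | Nc1nc2NC(Nc2c(=O)[nH]1)c1cc3cc(c1O)Oc1ccc(cc1)C[C@H]1CN(C(=O)OC(C)(C)C)[C@H](CN1C(=O)OC(C)(C)C)C3 | intermediate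
16 | N,N'-di-Boc-guanipiperazine A | Nc1nc2nc(-c3cc4cc(c3O)Oc3ccc(cc3)C[C@H]3CN(C(=O)OC(C)(C)C)[C@H](CN3C(=O)OC(C)(C)C)C4)[nH]c2c(=O)[nH]1 | intermediate
17 | guanipiperazine A | Nc1nc2nc(-c3cc4cc(c3O)Oc3ccc(cc3)C[C@H]3CN[C@H](CN3)C4)[nH]c2c(=O)[nH]1 | target

## Step count and risk

Total: 11 steps. Longest linear sequence: 10 steps (1 → 2 → 4 → 6 → 7 → 8 → 10 → 11 → 12 → 16 → 17; step 2 is the parallel branch).

**Step 7 (key step).** The most likely failure is that ring closure loses to intermolecular coupling and to capture of the phenoxonium ion by methanol, because the 14-membered cyclophane is strained; over-oxidation of the product phenol is a second drain.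

The fallback changes the bond-forming principle from phenol oxidation to a CuI-mediated Ullmann etherification, with the roles of the two rings fixed by constitution. It sets out from 2 and returns at 11. Compound 2 is coupled (EDC·HCl, HOBt, N-methylmorpholine, DMF) with commercial N-Boc-L-tyrosine to give methyl N-Boc-L-tyrosyl-3,5-dibromo-L-tyrosinate F1. Formic acid and then hot sec-butanol/toluene, as in step 4, close it to (3S,6S)-3-(3,5-dibromo-4-hydroxybenzyl)-6-(4-hydroxybenzyl)piperazine-2,5-dione F2. BH3·THF, as in step 5, reduces this to (2S,5S)-2-(3,5-dibromo-4-hydroxybenzyl)-5-(4-hydroxybenzyl)piperazine F3, and Boc2O then gives di-tert-butyl (2S,5S)-2-(3,5-dibromo-4-hydroxybenzyl)-5-(4-hydroxybenzyl)piperazine-1,4-dicarboxylate F4. Benzyl bromide with KHCO3 in DMF should alkylate only the far more acidic dibromophenol, giving di-tert-butyl (2S,5S)-2-[4-(benzyloxy)-3,5-dibromobenzyl]-5-(4-hydroxybenzyl)piperazine-1,4-dicarboxylate F5. CuI, N,N-dimethylglycine and Cs2CO3 in dioxane at 100 °C and high dilution then join the free ring B phenol oxygen to one of the two equivalent bromine-bearing carbons of ring A, giving N,N'-di-Boc-O-benzyl-bromopiperazinomycin F6. Hydrogenolysis (H2, Pd/C, Et3N) removes the remaining bromine and the benzyl group and delivers 11.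

**Step 10.** The most likely failure is incomplete oxidative ring closure: the salicylidene Schiff base 14 is stabilised by its internal hydrogen bond and may stall or hydrolyse back, while 13 is consumed by air oxidation.

The fallback closes the imidazole by dehydration at the acid oxidation level (classical Traube closure). It sets out from 12 and returns at 16. Pinnick oxidation (NaClO2, NaH2PO4, 2-methyl-2-butene, tBuOH/H2O) gives the ring A carboxylic acid N,N'-di-Boc-carboxypiperazinomycin F7. EDC·HCl/HOBt coupling with 13 (freed with Et3N in DMF) acylates the 5-amino group and gives the 5-amido-2,6-diaminopyrimidinone F8. Cyclodehydration in hot aqueous NaOH, to which Boc carbamates are stable, gives 16.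

**Step 9.** The most likely failure is low conversion, because the ArOMgCl phenoxide of the strained cyclophane, flanked by the aryloxy group, may react sluggishly, and condensation of the hydroxymethyl stage to diarylmethanes may compete.

The fallback separates C–C bond formation from oxidation. It sets out from 11 and returns at 12. Lederer–Manasse hydroxymethylation (aqueous formaldehyde, NaOH, dioxane/H2O, rt) at the only free ortho position gives the salicyl alcohol N,N'-di-Boc-(hydroxymethyl)piperazinomycin F9. MnO2 in CHCl3 then oxidises the benzylic alcohol to 12.

**Step 3.** The most likely failure is competing O-acylation by the acidic dibromophenols, leading to aryl esters and oligomers of low solubility.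

The fallback avoids any activated carboxyl group. It sets out from 2 and returns at 6, bypassing 3, 4 and 5. Compound 2 is freed with Et3N and heated in sec-butanol/toluene so that the amino ester condenses head-to-tail with itself. No new compound arises on this path, which is entered as F0. The price is a possible partial epimerisation during the long heating, which would show as the trans diketopiperazine and would have to be removed by crystallisation.

## Further compounds

F1 | step 7 | methyl N-Boc-L-tyrosyl-3,5-dibromo-L-tyrosinate | CC(C)(C)OC(=O)N[C@@H](Cc1ccc(O)cc1)C(=O)N[C@@H](Cc1cc(Br)c(O)c(Br)c1)C(=O)OC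
F2 | step 7 | (3S,6S)-3-(3,5-dibromo-4-hydroxybenzyl)-6-(4-hydroxybenzyl)piperazine-2,5-dione | Oc1ccc(cc1)C[C@H]1C(=O)N[C@H](C(=O)N1)Cc1cc(Br)c(O)c(Br)c1
F3 | step 7 | (2S,5S)-2-(3,5-dibromo-4-hydroxybenzyl)-5-(4-hydroxybenzyl)piperazine | Oc1ccc(cc1)C[C@H]1CN[C@H](CN1)Cc1cc(Br)c(O)c(Br)c1
F4 | step 7 | di-tert-butyl (2S,5S)-2-(3,5-dibromo-4-hydroxybenzyl)-5-(4-hydroxybenzyl)piperazine-1,4-dicarboxylate | Oc1ccc(cc1)C[C@H]1CN(C(=O)OC(C)(C)C)[C@H](CN1C(=O)OC(C)(C)C)Cc1cc(Br)c(O)c(Br)c1
F5 | step 7 | di-tert-butyl (2S,5S)-2-[4-(benzyloxy)-3,5-dibromobenzyl]-5-(4-hydroxybenzyl)piperazine-1,4-dicarboxylate | Oc1ccc(cc1)C[C@H]1CN(C(=O)OC(C)(C)C)[C@H](CN1C(=O)OC(C)(C)C)Cc1cc(Br)c(OCc2ccccc2)c(Br)c1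
F6 | step 7 | N,N'-di-Boc-O-benzyl-bromopiperazinomycin (ring A: 4-benzyloxy, 5-bromo, ether oxygen on C3) | c1ccccc1COc1c(Br)cc2cc1Oc1ccc(cc1)C[C@H]1CN(C(=O)OC(C)(C)C)[C@H](CN1C(=O)OC(C)(C)C)C2
F7 | step 10 | N,N'-di-Boc-carboxypiperazinomycin (CO2H on the ring A carbon ortho to OH) | OC(=O)c1cc2cc(c1O)Oc1ccc(cc1)C[C@H]1CN(C(=O)OC(C)(C)C)[C@H](CN1C(=O)OC(C)(C)C)C2
F8 | step 10 | N-(2,6-diamino-4-oxo-3,4-dihydropyrimidin-5-yl) amide of F7 | Nc1nc(N)c(NC(=O)c2cc3cc(c2O)Oc2ccc(cc2)C[C@H]2CN(C(=O)OC(C)(C)C)[C@H](CN2C(=O)OC(C)(C)C)C3)c(=O)[nH]1
F9 | step 9 | N,N'-di-Boc-(hydroxymethyl)piperazinomycin (CH2OH on the ring A carbon ortho to OH) | OCc1cc2cc(c1O)Oc1ccc(cc1)C[C@H]1CN(C(=O)OC(C)(C)C)[C@H](CN1C(=O)OC(C)(C)C)C2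
F0 | step 3 | none | none
A1 | alternative 1 | piperazinomycin | Oc1ccc2cc1Oc1ccc(cc1)C[C@H]1CN[C@H](CN1)C2
A2 | alternative 1 | open diaryl ether with two (S)-2-(benzyloxycarbonylamino)-3-oxopropyl arms (ring A: 4-hydroxy-3-aryloxy; ring B: 4-aryloxy) | Oc1ccc(cc1Oc1ccc(cc1)C[C@H](NC(=O)OCc1ccccc1)C=O)C[C@H](NC(=O)OCc1ccccc1)C=O
A3 | alternative 2 | N,N'-di-Boc-formylpiperazinomycin (identical with 12) | O=Cc1cc2cc(c1O)Oc1ccc(cc1)C[C@H]1CN(C(=O)OC(C)(C)C)[C@H](CN1C(=O)OC(C)(C)C)C2
A4 | alternative 2 | N,N'-di-Boc-guanipiperazine A (identical with 16) | Nc1nc2nc(-c3cc4cc(c3O)Oc3ccc(cc3)C[C@H]3CN(C(=O)OC(C)(C)C)[C@H](CN3C(=O)OC(C)(C)C)C4)[nH]c2c(=O)[nH]1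
A5 | alternative 3 | N,N'-dibenzyl-O-methylpiperazinomycin | COc1ccc2cc1Oc1ccc(cc1)C[C@H]1CN(Cc3ccccc3)[C@H](CN1Cc1ccccc1)C2
A6 | alternative 3 | 15-membered macrocyclic aryl ester (ring A oxygen acylated by the ring B para-carboxyl group; N,N'-dibenzyl, O-methyl) | COc1ccc2cc1OC(=O)c1ccc(cc1)C[C@H]1CN(Cc3ccccc3)[C@H](CN1Cc1ccccc1)C2
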